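Early in the violet run G reads 0.5 % after 25.0 h, the lag of two additions in sequence on X, and the reckoning starts from that lag.

in all of them: X 0.31 M

| charge | L | E | temperature | remark | time |
|---|---|---|---|---|---|
| violet | 0.46 M | 6.2 mM | 40 °C | run made earlier |  |
| ochre | 0.92 M | 6.2 mM | 62 °C | run made earlier |  |
| green | 1.9 M | 6.2 mM | 40 °C | run made earlier |  |
| winter | 0.465 M | 6.20 mM |  | at 70 °C until 25 h, from then on at 30 °C | 50 h |
| autumn | 2.00 M | 6.20 mM |  | at 70 °C throughout | 50 h |

| run | time / h | G / % |
|---|---|---|
| violet | 25.0 | 0.5 |
| violet | 48.0 | 0.4 |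
| violet | 96.0 | 3.0 |
| violet | 120 | 6.1 |
| ochre | 3.00 | 1.2 |
| ochre | 8.00 | 7.3 |
| ochre | 15.0 | 18.1 |
| ochre | 25.0 | 31.9 |
| green | 12.0 | 1.6 |
| green | 40.0 | 9.9 |
| green | 72.0 | 22.8 |
| green | 120 | 40.9 |

(each reading ± 0.5 percentage points)

- which of the two ends with the higher amount of G, in percent of the X charged ("neither" if they lie within 2 percentage points) (winter / autumn / neither)
- G at the end, in percent of the X charged, winter
- G at the end, in percent of the X charged, autumn

The quantity to carry is the turnover count n = k·c_L·t. If both additions run pseudo-first-order with one common k, G as a fraction of X is 1 − e^(−n)·(1 + n), and for small n this is 0.5·n·n. So a small reading gives n as the root of 2·G. The violet run at 120 h gives k = 0.00633 /M/h, and the green run at 40.0 h gives 0.00585 /M/h. These are close, though c_L differs 4.13 times, so c_L·t is the right clock.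

Two ways lead to k at 70 °C. Doubling every 10 degrees multiplies the violet value by 8, giving 0.0506 /M/h. The ochre run at 8.00 h gives 0.0519 /M/h, which is 8.20 times the violet value at 40 °C. Carrying that factor per degree onward gives the count constant 0.112 /M/h. The two part, and doubling is the one that cheats: the ochre run stands 22.0 K above the violet run, yet the factor read between them already exceeds 8.

For autumn, with c_L no lower than 1.38 M, my two counts give 99.6 % and 86.3 %, both high. For winter, 0.112 /M/h with c_L at the charge gives n = 1.30, and with the charge less 0.5·c_X it gives 0.865. That gives G of 21.5 % and 37.2 %. The 30 °C stage of winter adds a count of 0.0188. My estimate is about 29.4 % for winter, with 17.3 % from doubling and the early form.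

The forecast says autumn: winter 17 % (12 % to 23 %), autumn 95 % (85 % to 99 %), on the grounds of “a lag followed by a near-linear rise”. Its winter number is what doubling from the violet run gives.

The flasks give 27.4 % for winter and 99.7 % for autumn, so autumn ends higher.

    X + L → Q (k = 0.0964 /M/h, Ea = 95.0 kJ/mol)
    Q + E → D (k = 0.0567 /M/h, Ea = 88.0 kJ/mol)
    L + Q → G (k = 0.167 /M/h, Ea = 75.0 kJ/mol)
    (constants at 70 °C)

Winter lies between the two figures from 0.112 /M/h, and 10 percentage points above the forecast. Winter's stage at 70 °C lasts 25 h, longer than the 15 h half-life of X by its first addition at the charged amounts, and G reads 26.6 % at the change and 27.4 % at the end. In the neighbour of autumn, the same flask with 0.50 M of L, 0.112 /M/h with the charge less 0.5·c_X counts n = 1.93, so G = 57.3 %. The computed flask gives 47.9 %, with 23.2 % standing as Q, so the count runs 9.4 points high there.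

The data stem from a simulated flask with made-up constants; noise was put on by code.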